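**Retrosynthetic overview**

1. Agrandol 18 is traced back to the bis-MOM flavanone 14: the C8 prenyl group comes from a Stille coupling on the C8 iodide, and the two MOM ethers are removed last.
2. Ring C of 14 is cut at O1–C8a and C4–C4a in one operation, giving aryne 12 (C4a≡C8a of ring A) and the O-silylated (S)-β-hydroxy ester 11, which supplies O1, C2 (already S), C3, C4 and ring B.
3. The feature used: ring A carries O1 on C8a and the C4 carbonyl carbon on the neighbouring C4a, with the C5 oxygen directly beside C4a. This is the pattern a 3-alkoxyaryne takes up as nucleophile at C8a and electrophile at C4a.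
4. The aryne precursor 9 is made from 2-methoxyresorcinol by bis-MOM protection, C–H borylation and oxidation, bromination, retro-Brook silyl shift and triflation.
5. Ring order: ring A and ring B are bought; ring C is the only ring formed (step 8).

Key step: step 8

Remark: flavanone numbering is used throughout (O1, C2, C3, C4, C4a, C5 to C8, C8a; ring A benzo, ring C pyranone, ring B phenyl). Compounds 1, 10 and 16 and both enantiomers of methyl 3-hydroxy-3-phenylpropanoate are assumed to be purchasable.

**Route**

Step 1
Reactants: 1 2-methoxyresorcinol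
Product: 2 2-methoxy-1,3-bis(methoxymethoxy)benzene
Conditions: NaH, MOMCl, DMF, 0 → 23 °C
Reagents that add atoms: chloromethyl methyl ether, COCCl
Why: Williamson-type O-alkylation of both phenoxides should give MOM ethers that tolerate the later organolithium, fluoride and palladium steps and come off under mild acid.

Step 2
Reactants: 2 2-methoxy-1,3-bis(methoxymethoxy)benzene
Product: 3 2-[4-methoxy-3,5-bis(methoxymethoxy)phenyl]-4,4,5,5-tetramethyl-1,3,2-dioxaborolane
Conditions: [Ir(OMe)(cod)]2 (cat.), 4,4'-di-tert-butyl-2,2'-bipyridine (cat.), B2pin2, THF, 80 °C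
Reagents that add atoms: bis(pinacolato)diboron, CC1(C)OB(OC1(C)C)B1OC(C)(C)C(C)(C)O1
Why: iridium-catalysed C–H borylation is governed by sterics, and in this 1,2,3-trisubstituted arene only the carbon para to the methoxy group has no ortho substituent.

Step 3
Reactants: 3 2-[4-methoxy-3,5-bis(methoxymethoxy)phenyl]-4,4,5,5-tetramethyl-1,3,2-dioxaborolane
Product: 4 4-methoxy-3,5-bis(methoxymethoxy)phenol
Conditions: H2O2 (30% aq.), NaOH, THF, 0 °C; then aq. NH4Cl
Reagents that add atoms: hydrogen peroxide, OO
Why: oxidation of the arylboronate with basic peroxide (1,2-shift of the aryl group from boron to oxygen) should give the phenol while the base-stable MOM acetals are untouched.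

Step 4
Reactants: 4 4-methoxy-3,5-bis(methoxymethoxy)phenol
Product: 5 2-bromo-4-methoxy-3,5-bis(methoxymethoxy)phenol
Conditions: NBS (1.0 equiv), CH2Cl2, −78 → 0 °C
Reagents that add atoms: N-bromosuccinimide, BrN1C(=O)CCC1=O
Why: electrophilic aromatic bromination of a strongly activated phenol whose two free positions are equivalent and both ortho to the hydroxyl, so one equivalent of NBS at low temperature should give a single mono-bromide.

Step 5
Reactants: 5 2-bromo-4-methoxy-3,5-bis(methoxymethoxy)phenol
Product: 6 [2-bromo-4-methoxy-3,5-bis(methoxymethoxy)phenoxy]trimethylsilane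
Conditions: HMDS, THF, 65 °C; then evaporation
Reagents that add atoms: hexamethyldisilazane, C[Si](C)(C)N[Si](C)(C)C
Why: O-silylation of the phenol with HMDS gives only ammonia as by-product and places the silyl group for the migration in step 6.

Step 6
Reactants: 6 [2-bromo-4-methoxy-3,5-bis(methoxymethoxy)phenoxy]trimethylsilane
Product: 9 3,5-bis(methoxymethoxy)-4-methoxy-2-(trimethylsilyl)phenyl trifluoromethanesulfonate, via aryllithium 7 (not isolated), via lithium silylphenoxide 8 (not isolated)
Conditions: n-BuLi (1.05 equiv), THF, −78 °C; then Tf2O, −78 → 0 °C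
Reagents that add atoms: trifluoromethanesulfonic anhydride, O=S(=O)(OS(=O)(=O)C(F)(F)F)C(F)(F)F
Why: bromine–lithium exchange gives an aryllithium that undergoes 1,3 O→C silyl migration (retro-Brook rearrangement), and trapping the phenoxide with Tf2O is the standard entry to ortho-silylaryl triflates.

Step 7
Reactants: 10 methyl (S)-3-hydroxy-3-phenylpropanoate
Product: 11 methyl (S)-3-phenyl-3-[(trimethylsilyl)oxy]propanoate
Conditions: HMDS, TMSCl (cat.), CH2Cl2, 23 °C; filtration, evaporation
Reagents that add atoms: hexamethyldisilazane, C[Si](C)(C)N[Si](C)(C)C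
Why: O-silylation of the secondary alcohol replaces the O–H proton by a fluoride-labile group, so that step 8 can release the alkoxide with no proton donor in the flask, and it does not touch the stereocenter.

Step 8
Reactants: 9 3,5-bis(methoxymethoxy)-4-methoxy-2-(trimethylsilyl)phenyl trifluoromethanesulfonate; 11 methyl (S)-3-phenyl-3-[(trimethylsilyl)oxy]propanoate
Product: 14 (2S)-6-methoxy-5,7-bis(methoxymethoxy)-2-phenyl-2,3-dihydro-4H-chromen-4-one, via aryne 12 (not isolated), via aryl cesium adduct 13 (not isolated)
Conditions: 9 (1.3 equiv), CsF (1.1 equiv), 18-crown-6 (0.3 equiv), THF, 23 → 40 °C; then pH 7 phosphate buffer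
Reagents that add atoms: none
Why: Proposed new method: fluoride from CsF cleaves the O–Si bond of 11 to a cesium alkoxide and the C–Si bond of 9 to aryne 12, the alkoxide adds at C8a to form O1–C8a, and the aryl anion 13 at C4a attacks the ester to form C4–C4a and expel methoxide, which is captured on silicon by remaining 9 or 11 and thereby carries the chain on. The closest known reaction type is the fluoride-induced annulation of arynes with methyl salicylates to xanthones (O-arylation followed by intramolecular acyl capture of the aryl anion), and an aliphatic β-silyloxy ester has not been shown as the partner. Ring C closes by 6-exo-trig attack of the C4a carbanion on the ester carbonyl. No stereocenter is formed: C2 comes with 10 in the S configuration, its C–O bond is never broken, and the descriptor stays S because O1, phenyl and C3 keep their rank order. The step needs O-addition at C8a and not at C4a, which the C5 OMOM group secures by inductive distortion of the aryne (charge builds at C4a beside that oxygen) together with the unhindered C8–H beside C8a. It also needs acyl capture to outrun protonation, which is why the hydroxyl proton is replaced by silicon, the solvent is aprotic and fluoride is held near one equivalent, so that no free methoxide is left to open ring C by retro-oxa-Michael reaction and racemise C2.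

Step 9
Reactants: 14 (2S)-6-methoxy-5,7-bis(methoxymethoxy)-2-phenyl-2,3-dihydro-4H-chromen-4-one
Product: 15 (2S)-8-iodo-6-methoxy-5,7-bis(methoxymethoxy)-2-phenyl-2,3-dihydro-4H-chromen-4-one
Conditions: NIS, DMF, 23 °C, dark
Reagents that add atoms: N-iodosuccinimide, IN1C(=O)CCC1=O
Why: electrophilic aromatic iodination should go to C8, the only unsubstituted carbon of ring A (ortho to O1 and the C7 OMOM group, para to the C5 OMOM group), while ring B is unactivated and the neutral medium spares the MOM ethers and C2.

Step 10
Reactants: 15 (2S)-8-iodo-6-methoxy-5,7-bis(methoxymethoxy)-2-phenyl-2,3-dihydro-4H-chromen-4-one; 16 tributyl(3-methylbut-2-en-1-yl)stannane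
Product: 17 (2S)-6-methoxy-5,7-bis(methoxymethoxy)-8-(3-methylbut-2-en-1-yl)-2-phenyl-2,3-dihydro-4H-chromen-4-one
Conditions: Pd(PPh3)4 (cat.), DMF, 90 °C
Reagents that add atoms: none
Why: Stille coupling (oxidative addition of the C8 iodide to zerovalent palladium, transmetalation, reductive elimination at the unsubstituted allyl terminus) should give the linear prenyl group under neutral conditions that leave C2 and the MOM ethers intact.

Step 11
Reactants: 17 (2S)-6-methoxy-5,7-bis(methoxymethoxy)-8-(3-methylbut-2-en-1-yl)-2-phenyl-2,3-dihydro-4H-chromen-4-one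
Product: 18 agrandol, (2S)-5,7-dihydroxy-6-methoxy-8-(3-methylbut-2-en-1-yl)-2-phenyl-2,3-dihydro-4H-chromen-4-one
Conditions: HCl (3 M aq.), MeOH, 23 → 40 °C
Reagents that add atoms: none
Why: acid-catalysed transacetalisation to methanol removes both MOM groups under conditions mild enough that the trisubstituted olefin should not be protonated and ring C, which opens under base, keeps its S configuration.

**Compound list**

1 | 2-methoxyresorcinol (2-methoxybenzene-1,3-diol) | COc1c(O)cccc1O | starting material
2 | 2-methoxy-1,3-bis(methoxymethoxy)benzene | COCOc1cccc(OCOC)c1OC | intermediate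
3 | 2-[4-methoxy-3,5-bis(methoxymethoxy)phenyl]-4,4,5,5-tetramethyl-1,3,2-dioxaborolane | COCOc1cc(B2OC(C)(C)C(C)(C)O2)cc(OCOC)c1OC | intermediate
4 | 4-methoxy-3,5-bis(methoxymethoxy)phenol | COCOc1cc(O)cc(OCOC)c1OC | intermediate
5 | 2-bromo-4-methoxy-3,5-bis(methoxymethoxy)phenol | COCOc1cc(O)c(Br)c(OCOC)c1OC | intermediate
6 | [2-bromo-4-methoxy-3,5-bis(methoxymethoxy)phenoxy]trimethylsilane | COCOc1cc(O[Si](C)(C)C)c(Br)c(OCOC)c1OC | intermediate
7 | [4-methoxy-2,6-bis... aryllithium] 3-methoxy-2,4-bis(methoxymethoxy)-6-(trimethylsilyloxy)phenyllithium (formed in the flask) | COCOc1cc(O[Si](C)(C)C)c([Li])c(OCOC)c1OC | intermediate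
8 | lithium 4-methoxy-3,5-bis(methoxymethoxy)-2-(trimethylsilyl)phenoxide (formed in the flask) | COCOc1cc([O-])c([Si](C)(C)C)c(OCOC)c1OC.[Li+] | intermediate
9 | 3,5-bis(methoxymethoxy)-4-methoxy-2-(trimethylsilyl)phenyl trifluoromethanesulfonate | C[Si](C)(C)c1c(OS(=O)(=O)C(F)(F)F)cc(OCOC)c(OC)c1OCOC | intermediate
10 | methyl (S)-3-hydroxy-3-phenylpropanoate | COC(=O)C[C@@H](c1ccccc1)O | starting material
11 | methyl (S)-3-phenyl-3-[(trimethylsilyl)oxy]propanoate | COC(=O)C[C@@H](c1ccccc1)O[Si](C)(C)C | intermediate
12 | 4-methoxy-3,5-bis(methoxymethoxy)benzyne (1,2-didehydrobenzene; formed in the flask) | COCOC1=CC#CC(OCOC)=C1OC | intermediate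
13 | cesium 2-{[(1S)-3-methoxy-3-oxo-1-phenylpropyl]oxy}-5-methoxy-4,6-bis(methoxymethoxy)benzenide (formed in the flask) | COC(=O)C[C@@H](c1ccccc1)Oc1cc(OCOC)c(OC)c(OCOC)[c-]1.[Cs+] | intermediate
14 | (2S)-6-methoxy-5,7-bis(methoxymethoxy)-2-phenyl-2,3-dihydro-4H-chromen-4-one | COCOc1cc2c(c(OCOC)c1OC)C(=O)C[C@@H](c1ccccc1)O2 | intermediate
15 | (2S)-8-iodo-6-methoxy-5,7-bis(methoxymethoxy)-2-phenyl-2,3-dihydro-4H-chromen-4-one | COCOc1c(I)c2c(c(OCOC)c1OC)C(=O)C[C@@H](c1ccccc1)O2 | intermediate
16 | tributyl(3-methylbut-2-en-1-yl)stannane | CCCC[Sn](CCCC)(CCCC)CC=C(C)C | starting material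
17 | (2S)-6-methoxy-5,7-bis(methoxymethoxy)-8-(3-methylbut-2-en-1-yl)-2-phenyl-2,3-dihydro-4H-chromen-4-one | COCOc1c(CC=C(C)C)c2c(c(OCOC)c1OC)C(=O)C[C@@H](c1ccccc1)O2 | intermediate
18 | agrandol, (2S)-5,7-dihydroxy-6-methoxy-8-(3-methylbut-2-en-1-yl)-2-phenyl-2,3-dihydro-4H-chromen-4-one | COc1c(O)c(CC=C(C)C)c2c(c1O)C(=O)C[C@@H](c1ccccc1)O2 | target

**Summary**

Total step count: 11. Longest linear sequence: 10 steps (steps 1 to 6, then 8 to 11); step 7 is a one-step side branch.

Steps most likely to fail:

1. Step 8 (proposed new method). The C4a aryl anion may be protonated before it reaches the ester, either by adventitious water or by internal transfer of a C3 proton followed by loss of the aryloxide. Enantiopurity may also erode through base-mediated opening of ring C. Fallback by known chemistry, setting out from bromophenol 5: Mitsunobu etherification with methyl (R)-3-hydroxy-3-phenylpropanoate (COC(=O)C[C@H](c1ccccc1)O; PPh3, DIAD, THF, 0 °C) should proceed with inversion to give methyl (S)-3-[2-bromo-4-methoxy-3,5-bis(methoxymethoxy)phenoxy]-3-phenylpropanoate F1. Parham cyclisation (n-BuLi, THF, −100 °C, acetic acid quench at −78 °C) then generates the same C4a carbanion by bromine–lithium exchange at a temperature where the released methoxide should not open ring C. The route is rejoined at 14.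

2. Step 10. Transmetalation at the doubly ortho-oxygenated C8 may be slow, so that reductive loss of iodine competes, and allylic transposition may give the 1,1-dimethylallyl isomer. Fallback from 15: Stille coupling with allyltributylstannane (Pd(PPh3)4, DMF, 80 °C), which has no regiochemical ambiguity, gives (2S)-8-allyl-6-methoxy-5,7-bis(methoxymethoxy)-2-phenyl-2,3-dihydro-4H-chromen-4-one F2. Cross metathesis with 2-methylbut-2-ene (second-generation Grubbs catalyst, RuCl2(=CHPh)(H2IMes)(PCy3), CH2Cl2, 40 °C) then builds the prenyl terminus. The route is rejoined at 17.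

3. Step 11. Acid may promote addition of the freed C7 hydroxyl to the prenyl double bond (chroman formation) or hydration of the olefin during acetal cleavage. Fallback from 15: the MOM groups are removed before the prenyl group is present (HCl, MeOH, 40 °C) to give (2S)-5,7-dihydroxy-8-iodo-6-methoxy-2-phenyl-2,3-dihydro-4H-chromen-4-one F3. Stille coupling of this free diphenol with 16 (Pd(PPh3)4, DMF, 80 °C) then delivers the target 18 directly, with no acid step after prenylation.

Further compounds
F1 | step 8 | methyl (S)-3-[2-bromo-4-methoxy-3,5-bis(methoxymethoxy)phenoxy]-3-phenylpropanoate | COC(=O)C[C@@H](c1ccccc1)Oc1cc(OCOC)c(OC)c(OCOC)c1Br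
F2 | step 10 | (2S)-8-allyl-6-methoxy-5,7-bis(methoxymethoxy)-2-phenyl-2,3-dihydro-4H-chromen-4-one | COCOc1c(CC=C)c2c(c(OCOC)c1OC)C(=O)C[C@@H](c1ccccc1)O2
F3 | step 11 | (2S)-5,7-dihydroxy-8-iodo-6-methoxy-2-phenyl-2,3-dihydro-4H-chromen-4-one | COc1c(O)c(I)c2c(c1O)C(=O)C[C@@H](c1ccccc1)O2
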